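In a closed, stirred vessel at fixed temperature and volume, substrate is consumed in the presence of partner and a little initiator. We want to know how much has reacted at the end of the flasks grey, violet and red, which differ in partner.

| setting | summer | autumn | grey | violet | red |
|---|---|---|---|---|---|
| substrate | 0.40 M | 0.40 M | 0.40 M | 0.40 M | 0.40 M |
| partner | 0.61 equiv | 1 equiv | 0.700 equiv | 0.910 equiv | 1.20 equiv |
| initiator | 2.5 mol% | 2.5 mol% | 2.5 mol% | 2.5 mol% | 2.5 mol% |
| remark | run made earlier | run made earlier |  |  |  |
| time |  |  | 6.0 h | 6.0 h | 6.0 h |

| run | time / h | substrate / % | product / % |
|---|---|---|---|
| summer | 0.167 | 96 | 2 |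
| summer | 0.500 | 91 | 8 |
| summer | 0.833 | 81 | 11 |
| summer | 1.33 | 74 | 12 |
| summer | 2.00 | 73 | 14 |
| summer | 2.50 | 70 | 14 |
| summer | 3.00 | 63 | 18 |
| autumn | 0.417 | 88 | 9 |
| autumn | 0.833 | 78 | 13 |
| autumn | 1.33 | 68 | 16 |
| autumn | 1.50 | 70 | 18 |
| autumn | 2.00 | 60 | 18 |
| autumn | 2.50 | 55 | 19 |
| autumn | 3.00 | 55 | 22 |

(readings scatter by 2 percentage points)

- part of the substrate that has reacted at the end, grey
- part of the substrate that has reacted at the end, violet
- part of the substrate that has reacted at the end, red
- what raising the equivalents of partner from its lowest to its highest value here does to the part of the substrate that has reacted (changes below 5 percentage points count as none) (it rises / no change / it falls)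

- the numbers in the tables scatter with a standard deviation of 2 percentage points
- what has gone from substrate into another species counts as reacted, even if it can come back

We follow substrate rather than product: in the autumn run at 3.00 h, the readings show 45.0% of the substrate gone while product reads 22%, and what has gone into another species counts as reacted. Our tool is the running half-life h. If A is the fraction of substrate left at time t, then h = t·ln(2)/ln(1/A), the half-life a single pseudo-first-order loss would need to reach that reading.

We build our own reckoning in stages, starting with the autumn run. With one steady loss and the early autumn reading, h is 2.32 h at 0.833 h, and that steady loss reckons to 83.3% reacted after 6.0 h. Now we add the slowing: by 3.00 h, the autumn readings give a longer h of 3.48 h, and holding that value gives 69.7%. If the lengthening continues at the same pace, the running half-life at the asked time, at 1 equiv of partner, is 5.08 h.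

Last comes partner. In the summer run, h goes from 2.74 h to 4.50 h, which extends to 6.94 h. Read from these two runs, h varies as partner to the power −m, with m = 0.632. Our rule then gives grey h = 6.36 h, and we expect 48.0% reacted in grey, 53.8% in violet and 60.1% in red. That is a rise of 12 percentage points.

The forecast says 50%, 56% and 63%, somewhat above our values, and it rises. Its ground for the curve: “It also slows with time, through partner depletion, initiator decay, or reversibility.”

The flasks give 50.5%, 58.9% and 67.4%, and it rises by 17 points, so the forecast stands.

    initiator → 2 initiating radical (k = 6.50 × 10⁻⁵ /s)
    substrate + initiating radical → capped initiator + first chain carrier (k = 19000 /M/s)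
    partner + first chain carrier ⇌ product + second chain carrier (K = 0.630, k = 1300 /M/s)
    substrate + second chain carrier → released group + first chain carrier (k = 930 /M/s)
    2 first chain carrier → ended chains A (k = 3.00 × 10⁸ /M/s)
    2 second chain carrier → ended chains B (k = 8.00 × 10⁷ /M/s)
    substrate + released group ⇌ idle adduct, settled at all times (K = 250 /M)
    partner ⇌ dormant form (K = 1.10, k = 6.00 × 10⁻⁵ /s)

Grey's result means a running half-life of 5.91 h, against our 6.36 h. Grey holds something that number doesn't show: there the forward rate at which partner meets first chain carrier, over the forward rate of its turning into dormant form, falls from 0.82 at 1.33 h to 0.49 at 6.0 h, and the half-life of partner by that turning's forward rate alone is 3.2 h at 1.33 h. Grey ends with 0.0955 M of dormant form.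

The neighbour of grey charged with 2.80 equiv of partner gets h = 2.65 h from our rule, hence 79.2% reacted. The computed flask gives 85.2%.

(The earlier runs and the new flask are simulated with made-up constants, noise included.)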